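**Overview**

- Locants follow daucane: C1 (quaternary, angular methyl), C2, C3, C4 (carbinol bearing isopropyl) and C5 (ring-fusion CH) form the five-membered ring; C1, C5, C6, C7, C8, C9 and C10 form the seven-membered ring. β is the face of the C1 methyl.
- Retrosynthetic cuts, in order: the acetate and 4-methoxybenzoate C–O bonds; the C4–isopropyl bond (back to a cyclopentanone); the C8–CH3 bond (back to an enol triflate); then the seven-membered ring at C6–C7 and C1–C10. This leaves a cyclopentenyl acylsilane (C1–C6) and a four-carbon β-alkoxy enone (C7–C10).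
- Enabling feature: in the seven-membered ring, oxygenated C6, the C7 methylene and C8 of the C8=C9 alkene are a three-carbon unit that can be folded into a 1-silyloxy-2-oxidocyclopropane. Flanked by C5=C1 of the cyclopentene and by C9=C10, this is a cis-divinylcyclopropane, and its Cope rearrangement makes the most congested bond, quaternary C1 to oxygenated C10.
- Forward order: the five-membered ring is bought as 3-methylcyclopentenone and converted into the acylsilane; the seven-membered ring is annulated onto it in one operation; C8 methylation, C5/C6 adjustment, esterification, isopropyl addition at C4 and PMB-to-acetate exchange at C10 follow. No further ring is formed.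
- Stereochemistry: a CBS reduction sets a temporary C4 silyloxy centre that steers C1; C10 follows from the E enol ether and the boat transition state. C5 comes from kinetic protonation, C6 from thermodynamic ketyl reduction, and C4 from isopropyl addition anti to the C5–C6 bond.

Key step: step 8

Remark: metal residues are booked as they stand after an aqueous quench (hydroxide, or the halide the equation supplies); the quench medium itself is treated as work-up.

**Route**

Step 1
Reactants: 1 3-methylcyclopent-2-en-1-one
Product: 3 2-bromo-3-methylcyclopent-2-en-1-one, via trans-dibromide 2 (not isolated)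
Conditions: Br2, CH2Cl2, 0 °C; then Et3N, 0 °C → rt
Reagents that add atoms: bromine, BrBr
Why: Anti addition of bromine to the enone followed by amine-induced E1cB loss of HBr from the α-position (α-bromination by addition–elimination) should leave bromine on C2 alone, since only the α-hydrogen of 2 is acidic; no stereocentre survives.

Step 2
Reactants: 3 2-bromo-3-methylcyclopent-2-en-1-one
Product: 4 (S)-2-bromo-3-methylcyclopent-2-en-1-ol
Conditions: (R)-1-methyl-3,3-diphenyltetrahydro-1H,3H-pyrrolo[1,2-c][1,3,2]oxazaborole (10 mol%), BH3·SMe2, THF, −20 °C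
Reagents that add atoms: none
Why: CBS (oxazaborolidine-catalysed borane) reduction, in which the 2-bromovinyl arm acts as the large ketone substituent, so that the (R)-catalyst should deliver hydride to the face giving the (S)-carbinol, the future temporary C4 stereocentre.

Step 3
Reactants: 4 (S)-2-bromo-3-methylcyclopent-2-en-1-ol
Product: 5 (S)-(2-bromo-3-methylcyclopent-2-en-1-yloxy)(tert-butyl)dimethylsilane
Conditions: TBSCl, imidazole, DMF, rt
Reagents that add atoms: tert-butyldimethylsilyl chloride, CC(C)(C)[Si](C)(C)Cl
Why: Imidazole-promoted silylation of the secondary allylic alcohol (silyl ether formation) should be uneventful and leaves the stereocentre untouched.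

Step 4
Reactants: 5 (S)-(2-bromo-3-methylcyclopent-2-en-1-yloxy)(tert-butyl)dimethylsilane
Product: 7 (S)-5-(tert-butyldimethylsilyloxy)-2-methylcyclopent-1-ene-1-carbaldehyde, via vinyllithium 6 (not isolated)
Conditions: t-BuLi (2.1 equiv), THF, −78 °C; DMF, −78 → 0 °C; aq. NH4Cl
Reagents that add atoms: N,N-dimethylformamide, CN(C)C=O
Why: Bromine–lithium exchange gives a vinyllithium that cannot β-eliminate within the five-membered ring and is formylated by DMF (Bouveault aldehyde synthesis) before any oxygen-to-carbon silyl shift at −78 °C; the stereocentre is not involved.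

Step 5
Reactants: 7 (S)-5-(tert-butyldimethylsilyloxy)-2-methylcyclopent-1-ene-1-carbaldehyde
Product: 8 [(S)-5-(tert-butyldimethylsilyloxy)-2-methylcyclopent-1-en-1-yl](dimethylphenylsilyl)methanol (both carbinol epimers)
Conditions: PhMe2SiLi, THF, −78 °C; aq. NH4Cl at −78 °C
Reagents that add atoms: dimethylphenylsilyllithium, [Li][Si](C)(C)c1ccccc1
Why: 1,2-Addition of the silyllithium to the aldehyde (the fully substituted β-carbon blocks conjugate addition), with a cold quench so that neither Brook rearrangement nor silyl transfer between the two oxygens can set in; the new carbinol centre is formed unselectively and is erased in step 6.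

Step 6
Reactants: 8 [(S)-5-(tert-butyldimethylsilyloxy)-2-methylcyclopent-1-en-1-yl](dimethylphenylsilyl)methanol
Product: 9 [(S)-5-(tert-butyldimethylsilyloxy)-2-methylcyclopent-1-en-1-yl](dimethylphenylsilyl)methanone
Conditions: Dess–Martin periodinane, pyridine, CH2Cl2, 0 °C → rt
Reagents that add atoms: none
Why: Dess–Martin oxidation of the α-silyl carbinol under buffered, non-basic conditions should give the acylsilane without Brook rearrangement or desilylation.

Step 7
Reactants: 10 (E)-4-methoxybut-3-en-2-one
Product: 11 (E)-4-(4-methoxybenzyloxy)but-3-en-2-one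
Conditions: 4-methoxybenzyl alcohol, pyridinium p-toluenesulfonate (cat.), toluene, 60 °C, reduced pressure (MeOH removed)
Reagents that add atoms: (4-methoxyphenyl)methanol, COc1ccc(CO)cc1
Why: Acid-catalysed addition–elimination at the β-carbon of the vinylogous ester (transetherification), driven by removal of methanol, should give the thermodynamically preferred E isomer.

Step 8
Reactants: 11 (E)-4-(4-methoxybenzyloxy)but-3-en-2-one; 9 [(S)-5-(tert-butyldimethylsilyloxy)-2-methylcyclopent-1-en-1-yl](dimethylphenylsilyl)methanone
Product: 16 (1S,4S,10R)-4-(tert-butyldimethylsilyloxy)-6-(dimethylphenylsilyloxy)-10-(4-methoxybenzyloxy)-1-methylbicyclo[5.3.0]deca-5,8-dien-8-yl trifluoromethanesulfonate (daucane locants), via lithium dienolate 12 (not isolated), via Brook precursor alkoxide 13 (not isolated), via cis-divinylcyclopropanolate 14 (not isolated), via cycloheptadienolate 15 (not isolated)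
Conditions: LiN(i-Pr)2, THF, −78 °C (11 → 12); then 9, −78 → −30 °C; then N-(5-chloropyridin-2-yl)triflimide, −78 → −20 °C
Reagents that add atoms: N-(5-chloropyridin-2-yl)-1,1,1-trifluoro-N-(trifluoromethylsulfonyl)methanesulfonamide, FC(F)(F)S(=O)(=O)N(c1ccc(Cl)cn1)S(=O)(=O)C(F)(F)F
Why: The cross-conjugated lithium enolate 12 adds to the acylsilane carbonyl of 9 (future C7–C6 bond) to give alkoxide 13, a 1,2-Brook shift of silicon from carbon to oxygen with 3-exo-trig attack of the resulting α-silyloxy allyl carbanion on the ketone gives the cis-divinylcyclopropanolate 14, and its oxyanion-accelerated [3,3] shift through a boat transition state breaks C6–C8 and forms C1–C10 to give the regiodefined C8 enolate 15, which is O-sulfonylated cold to 16. The closest known reaction type is the Brook-rearrangement-mediated [3+4] annulation of acryloylsilanes with lithium enolates of alkenyl methyl ketones (anionic oxy-Cope rearrangement of a cis-1,2-divinylcyclopropanediol derivative), followed by ordinary enolate O-triflation. The transient cyclopropane closes 3-exo-trig and the seven-membered ring closes by strain-releasing sigmatropic ring expansion of that cyclopropane, the new ring bond being C1–C10 at the quaternary carbon. C1 is controlled by the C4 silyloxy group, which stays on the outer face of the boat so that C10 bonds to the cyclopentene face anti to it and the methyl ends cis to the silyloxy group (1S), and C10 is controlled by the E enol ether geometry together with the ring-locked cyclopentene in the boat, which places the PMB ether and the C2 methylene on the same side of the new bond (10R, trans to the methyl). The step needs attack of the silyloxyallyl anion through its α-carbon (cyclopropane rather than [3+2] closure), which the fully substituted γ-carbon C1 enforces, kinetic deprotonation of 11 at its methyl group, which LiN(i-Pr)2 at −78 °C provides, and capture of 15 before proton transfer from C7 or E1cB loss of the C10 alkoxide, which the low-temperature pyridyl triflimide provides. The methyl group on C1 must point into the boat and will slow the [3,3] step, which is why the mixture is allowed to reach −30 °C before the triflimide is added.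

Step 9
Reactants: 16 the enol triflate of step 8; 17 methylmagnesium bromide
Product: 18 (1S,4S,10R)-4-(tert-butyldimethylsilyloxy)-6-(dimethylphenylsilyloxy)-10-(4-methoxybenzyloxy)-1,8-dimethylbicyclo[5.3.0]deca-5,8-diene (daucane locants)
Conditions: Fe(acac)3 (5 mol%), THF/NMP, −30 °C
Reagents that add atoms: none
Why: Iron-catalysed Kumada-type cross-coupling of an alkenyl triflate with a methyl Grignard reagent is complete within minutes at −30 °C, so the silyl enol ether, the silyl ether and the allylic PMB ether should survive; no stereocentre is formed.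

Step 10
Reactants: 18 the C8-methyl silyl enol ether of step 9
Product: 19 (1S,4S,5R,10R)-4-(tert-butyldimethylsilyloxy)-10-(4-methoxybenzyloxy)-1,8-dimethylbicyclo[5.3.0]dec-8-en-6-one (trans-fused; daucane locants)
Conditions: Bu4NF, AcOH, THF, −78 → −20 °C
Reagents that add atoms: none
Why: Fluoride cleaves the labile dimethylphenylsilyl enol ether in preference to the secondary TBS ether, and the acetic acid present protonates C5 of the enol(ate) under kinetic control on the α face, opposite the two flanking β substituents (C1 methyl and C4 silyloxy), which sets the trans ring fusion (5R); the cold buffered medium should prevent E1cB loss of the C4 silyloxy group and migration of the C8=C9 alkene into conjugation (protodesilylation of a silyl enol ether).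

Step 11
Reactants: 19 the trans-fused C6 ketone of step 10
Product: 20 (1S,4S,5S,6S,10R)-4-(tert-butyldimethylsilyloxy)-10-(4-methoxybenzyloxy)-1,8-dimethylbicyclo[5.3.0]dec-8-en-6-ol (daucane locants)
Conditions: SmI2, THF/H2O, 0 °C
Reagents that add atoms: none
Why: Single-electron (ketyl) reduction by SmI2 in wet THF proceeds through a pyramidal ketyl and carbanion that can settle before protonation, so it should give the thermodynamically preferred equatorial 6α-alcohol (6S), trans to the C5–C4 bond and clear of the 1,3-related angular methyl, where a hydride reagent attacking the open α face would give the epimer.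

Step 12
Reactants: 20 the C6 alcohol of step 11; 21 4-methoxybenzoyl chloride
Product: 22 (1S,4S,5S,6S,10R)-4-(tert-butyldimethylsilyloxy)-10-(4-methoxybenzyloxy)-1,8-dimethylbicyclo[5.3.0]dec-8-en-6-yl 4-methoxybenzoate (daucane locants)
Conditions: pyridine, 4-(dimethylamino)pyridine (cat.), CH2Cl2, 0 °C → rt
Reagents that add atoms: none
Why: Acylation of the only free hydroxyl under nucleophilic catalysis by 4-(dimethylamino)pyridine (acyl transfer); no stereocentre is touched.

Step 13
Reactants: 22 the C6 ester silyl ether of step 12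
Product: 23 (1S,4S,5R,6S,10R)-4-hydroxy-10-(4-methoxybenzyloxy)-1,8-dimethylbicyclo[5.3.0]dec-8-en-6-yl 4-methoxybenzoate (daucane locants)
Conditions: HF·pyridine, pyridine, THF, 0 °C → rt
Reagents that add atoms: none
Why: Acidic fluoride desilylation removes the secondary TBS ether while the ester, the PMB ether and the alkene stay, and the acidic medium suppresses 1,3-acyl migration from O6 to the new O4 hydroxyl.

Step 14
Reactants: 23 the C4 alcohol of step 13
Product: 24 (1S,5S,6S,10R)-10-(4-methoxybenzyloxy)-1,8-dimethyl-4-oxobicyclo[5.3.0]dec-8-en-6-yl 4-methoxybenzoate (daucane locants)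
Conditions: Dess–Martin periodinane, pyridine, CH2Cl2, 0 °C → rt
Reagents that add atoms: none
Why: Dess–Martin oxidation under buffered neutral conditions should give the cyclopentanone without enolisation, so that neither C5 epimerises nor the β-anisoyloxy group is eliminated.

Step 15
Reactants: 24 the C4 ketone of step 14; 25 isopropylmagnesium chloride
Product: 26 (1S,4R,5S,6S,10R)-4-hydroxy-4-isopropyl-10-(4-methoxybenzyloxy)-1,8-dimethylbicyclo[5.3.0]dec-8-en-6-yl 4-methoxybenzoate (daucane locants)
Conditions: CeCl3 (anhydrous), THF, −78 °C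
Reagents that add atoms: none
Why: Organocerium 1,2-addition: the weakly basic, strongly oxophilic isopropylcerium reagent should add to the ketone faster than it enolises it, reduces it by β-hydride transfer or attacks the aryl ester at −78 °C, and it should approach C4 from the α face, anti to the C5–C6 bond and the β angular methyl, giving the 4β-hydroxyl cis to that methyl (4R).

Step 16
Reactants: 26 the tertiary carbinol PMB ether of step 15
Product: 27 (1S,4R,5S,6S,10R)-4,10-dihydroxy-4-isopropyl-1,8-dimethylbicyclo[5.3.0]dec-8-en-6-yl 4-methoxybenzoate (daucane locants)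
Conditions: DDQ, CH2Cl2/pH 7 buffer, 0 °C
Reagents that add atoms: none
Why: Oxidative cleavage of the electron-rich PMB ether by DDQ (benzylic hydride abstraction, then hydrolysis of the oxocarbenium ion) should spare the electron-poor 4-methoxybenzoate, the alkene and the tertiary alcohol, and it leaves the C10–O bond and its configuration intact.

Step 17
Reactants: 27 the C4,C10 diol of step 16
Product: 28 CNP0256979.2, (1S,4R,5S,6S,10R)-10-acetoxy-4-hydroxy-4-isopropyl-1,8-dimethylbicyclo[5.3.0]dec-8-en-6-yl 4-methoxybenzoate (daucane locants)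
Conditions: Ac2O, pyridine, 4-(dimethylamino)pyridine (cat.), CH2Cl2, 0 °C → rt
Reagents that add atoms: acetic anhydride, CC(=O)OC(C)=O
Why: Acetylation under nucleophilic catalysis (acyl transfer) should be selective for the secondary allylic C10 hydroxyl, because the tertiary C4 hydroxyl flanked by the isopropyl group and the ring fusion is too hindered to react.

**Compound list**

1 | 3-methylcyclopent-2-en-1-one | CC1=CC(=O)CC1 | starting material
2 | trans-2,3-dibromo-3-methylcyclopentan-1-one (racemic, one enantiomer drawn) | O=C1CC[C@](C)(Br)[C@H]1Br | intermediate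
3 | 2-bromo-3-methylcyclopent-2-en-1-one | CC1=C(Br)C(=O)CC1 | intermediate
4 | (S)-2-bromo-3-methylcyclopent-2-en-1-ol | CC1=C(Br)[C@@H](O)CC1 | intermediate
5 | (S)-(2-bromo-3-methylcyclopent-2-en-1-yloxy)(tert-butyl)dimethylsilane | CC1=C(Br)[C@@H](O[Si](C)(C)C(C)(C)C)CC1 | intermediate
6 | [(S)-5-(tert-butyldimethylsilyloxy)-2-methylcyclopent-1-en-1-yl]lithium | CC1=C([Li])[C@@H](O[Si](C)(C)C(C)(C)C)CC1 | intermediate
7 | (S)-5-(tert-butyldimethylsilyloxy)-2-methylcyclopent-1-ene-1-carbaldehyde | CC1=C(C=O)[C@@H](O[Si](C)(C)C(C)(C)C)CC1 | intermediate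
8 | [(S)-5-(tert-butyldimethylsilyloxy)-2-methylcyclopent-1-en-1-yl](dimethylphenylsilyl)methanol, both carbinol epimers | C[Si](C)(c1ccccc1)C(O)C1=C(C)CC[C@@H]1O[Si](C)(C)C(C)(C)C | intermediate
9 | [(S)-5-(tert-butyldimethylsilyloxy)-2-methylcyclopent-1-en-1-yl](dimethylphenylsilyl)methanone | C[Si](C)(c1ccccc1)C(=O)C1=C(C)CC[C@@H]1O[Si](C)(C)C(C)(C)C | intermediate
10 | (E)-4-methoxybut-3-en-2-one | CO/C=C/C(C)=O | starting material
11 | (E)-4-(4-methoxybenzyloxy)but-3-en-2-one | COc1ccc(CO/C=C/C(C)=O)cc1 | intermediate
12 | lithium (E)-4-(4-methoxybenzyloxy)buta-1,3-dien-2-olate | C=C([O-])/C=C/OCc1ccc(OC)cc1.[Li+] | intermediate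
13 | lithium (E)-1-[(S)-5-(tert-butyldimethylsilyloxy)-2-methylcyclopent-1-en-1-yl]-1-(dimethylphenylsilyl)-5-(4-methoxybenzyloxy)-3-oxopent-4-en-1-olate, both epimers at the carbinolate carbon | C[Si](C)(c1ccccc1)C([O-])(CC(=O)/C=C/OCc1ccc(OC)cc1)C1=C(C)CC[C@@H]1O[Si](C)(C)C(C)(C)C.[Li+] | intermediate
14 | lithium (1S,2R)-2-(dimethylphenylsilyloxy)-2-[(S)-5-(tert-butyldimethylsilyloxy)-2-methylcyclopent-1-en-1-yl]-1-[(E)-2-(4-methoxybenzyloxy)ethenyl]cyclopropan-1-olate (the two alkenyl groups cis) | C[Si](C)(c1ccccc1)O[C@@]2(C3=C(C)CC[C@@H]3O[Si](C)(C)C(C)(C)C)C[C@]2([O-])/C=C/OCc1ccc(OC)cc1.[Li+] | intermediate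
15 | lithium (1S,4S,10R)-4-(tert-butyldimethylsilyloxy)-6-(dimethylphenylsilyloxy)-10-(4-methoxybenzyloxy)-1-methylbicyclo[5.3.0]deca-5,8-dien-8-olate (daucane locants) | C[Si](C)(c1ccccc1)OC=2CC([O-])=C[C@@H](OCc1ccc(OC)cc1)[C@@]3(C)CC[C@H](O[Si](C)(C)C(C)(C)C)C3=2.[Li+] | intermediate
16 | (1S,4S,10R)-4-(tert-butyldimethylsilyloxy)-6-(dimethylphenylsilyloxy)-10-(4-methoxybenzyloxy)-1-methylbicyclo[5.3.0]deca-5,8-dien-8-yl trifluoromethanesulfonate (daucane locants) | C[Si](C)(c1ccccc1)OC=2CC(OS(=O)(=O)C(F)(F)F)=C[C@@H](OCc1ccc(OC)cc1)[C@@]3(C)CC[C@H](O[Si](C)(C)C(C)(C)C)C3=2 | intermediate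
17 | methylmagnesium bromide | C[Mg]Br | starting material
18 | (1S,4S,10R)-4-(tert-butyldimethylsilyloxy)-6-(dimethylphenylsilyloxy)-10-(4-methoxybenzyloxy)-1,8-dimethylbicyclo[5.3.0]deca-5,8-diene (daucane locants) | C[Si](C)(c1ccccc1)OC=2CC(C)=C[C@@H](OCc1ccc(OC)cc1)[C@@]3(C)CC[C@H](O[Si](C)(C)C(C)(C)C)C3=2 | intermediate
19 | (1S,4S,5R,10R)-4-(tert-butyldimethylsilyloxy)-10-(4-methoxybenzyloxy)-1,8-dimethylbicyclo[5.3.0]dec-8-en-6-one, trans-fused (daucane locants) | O=C2CC(C)=C[C@@H](OCc1ccc(OC)cc1)[C@@]3(C)CC[C@H](O[Si](C)(C)C(C)(C)C)[C@H]23 | intermediate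
20 | (1S,4S,5S,6S,10R)-4-(tert-butyldimethylsilyloxy)-10-(4-methoxybenzyloxy)-1,8-dimethylbicyclo[5.3.0]dec-8-en-6-ol (daucane locants; 6α-OH) | O[C@H]2CC(C)=C[C@@H](OCc1ccc(OC)cc1)[C@@]3(C)CC[C@H](O[Si](C)(C)C(C)(C)C)[C@H]23 | intermediate
21 | 4-methoxybenzoyl chloride | COc1ccc(C(Cl)=O)cc1 | starting material
22 | (1S,4S,5S,6S,10R)-4-(tert-butyldimethylsilyloxy)-10-(4-methoxybenzyloxy)-1,8-dimethylbicyclo[5.3.0]dec-8-en-6-yl 4-methoxybenzoate (daucane locants) | COc1ccc(C(=O)O[C@H]2CC(C)=C[C@@H](OCc4ccc(OC)cc4)[C@@]3(C)CC[C@H](O[Si](C)(C)C(C)(C)C)[C@H]23)cc1 | intermediate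
23 | (1S,4S,5R,6S,10R)-4-hydroxy-10-(4-methoxybenzyloxy)-1,8-dimethylbicyclo[5.3.0]dec-8-en-6-yl 4-methoxybenzoate (daucane locants) | COc1ccc(C(=O)O[C@H]2CC(C)=C[C@@H](OCc4ccc(OC)cc4)[C@@]3(C)CC[C@H](O)[C@H]23)cc1 | intermediate
24 | (1S,5S,6S,10R)-10-(4-methoxybenzyloxy)-1,8-dimethyl-4-oxobicyclo[5.3.0]dec-8-en-6-yl 4-methoxybenzoate (daucane locants) | COc1ccc(C(=O)O[C@H]2CC(C)=C[C@@H](OCc4ccc(OC)cc4)[C@@]3(C)CCC(=O)[C@H]23)cc1 | intermediate
25 | isopropylmagnesium chloride | CC(C)[Mg]Cl | starting material
26 | (1S,4R,5S,6S,10R)-4-hydroxy-4-isopropyl-10-(4-methoxybenzyloxy)-1,8-dimethylbicyclo[5.3.0]dec-8-en-6-yl 4-methoxybenzoate (daucane locants) | COc1ccc(C(=O)O[C@H]2CC(C)=C[C@@H](OCc4ccc(OC)cc4)[C@@]3(C)CC[C@@](O)(C(C)C)[C@H]23)cc1 | intermediate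
27 | (1S,4R,5S,6S,10R)-4,10-dihydroxy-4-isopropyl-1,8-dimethylbicyclo[5.3.0]dec-8-en-6-yl 4-methoxybenzoate (daucane locants) | COc1ccc(C(=O)O[C@H]2CC(C)=C[C@@H](O)[C@@]3(C)CC[C@@](O)(C(C)C)[C@H]23)cc1 | intermediate
28 | CNP0256979.2; (3R,3aS,4S,8R,8aS)-8-acetoxy-3-hydroxy-6,8a-dimethyl-3-(propan-2-yl)-1,2,3,3a,4,5,8,8a-octahydroazulen-4-yl 4-methoxybenzoate; in daucane locants (1S,4R,5S,6S,10R), 10α-acetoxy, 6α-(4-methoxybenzoyloxy), 4β-hydroxy | COc1ccc(C(=O)O[C@H]2CC(C)=C[C@@H](OC(C)=O)[C@@]3(C)CC[C@@](O)(C(C)C)[C@H]23)cc1 | target

**Step count**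

Total: 17 steps. Longest linear sequence: 16 steps (steps 1–6 and 8–17 from 3-methylcyclopent-2-en-1-one); step 7 is a one-step side branch.

**Steps most likely to fail**

1. Step 8. The [3,3] ring expansion may be slowed by the methyl group that has to point into the boat. Cyclopropanolate 14 then accumulates, and enolate 15 appears only at a temperature where it loses the C10 alkoxide by E1cB or exchanges a proton with C7 before it is sulfonylated. The facial preference set by the remote C4 silyloxy group may also be only moderate.
   Fallback: the cascade is interrupted at the cyclopropane and the rearrangement is run on a neutral substrate. Setting out from 9 and 11, the enolate addition is carried out as before at −78 °C and 14 is captured with acetic anhydride as (1S,2R)-2-(dimethylphenylsilyloxy)-2-[(S)-5-(tert-butyldimethylsilyloxy)-2-methylcyclopent-1-en-1-yl]-1-[(E)-2-(4-methoxybenzyloxy)ethenyl]cyclopropyl acetate F1. Heating in toluene at 80–110 °C should bring about the classical thermal cis-divinylcyclopropane-to-cycloheptadiene Cope rearrangement through the same boat geometry, giving the C8 enol acetate F2, with no enolate present at the temperature the rearrangement needs. MeLi (2 equiv) in THF at −78 °C then cleaves the enol acetate much faster than the silyl enol ether and regenerates enolate 15 regiospecifically in the cold, where the pyridyl triflimide traps it at once. The sequence comes back to the route at 16.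

2. Step 11. The ketyl-derived carbanion may be protonated under kinetic control from the open α face, or the samarium may be held by the neighbouring silyloxy oxygen, so that the axial 6β-alcohol forms instead of the equatorial 6α-alcohol.
   Fallback: the configuration is set by inversion instead of by equilibration. Setting out from 19, Li[BH(s-Bu)3] in THF at −78 °C delivers hydride from the α face, away from the angular methyl, and should give the 6β-alcohol F3 on purpose. A Mitsunobu reaction with 4-methoxybenzoic acid (PPh3, DIAD, toluene, 0 °C → rt) then installs the ester with inversion at C6. The sequence comes back to the route at 22 and also saves the separate acylation.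

3. Step 15. Enolisation of the α-branched β-acyloxy cyclopentanone (with E1cB loss of 4-methoxybenzoate) and β-hydride transfer from the secondary organometallic may outrun 1,2-addition.
   Fallback: the isopropyl group is brought in as a masked sp2 nucleophile. Setting out from 24, isopropenylmagnesium bromide with CeCl3 in THF at −78 °C should add from the same α face to give the isopropenyl carbinol F4; the reagent is less basic and cannot deliver a β-hydride. Homogeneous hydrogenation with RhCl(PPh3)3 under H2 (1 atm, benzene, rt) then saturates the 1,1-disubstituted alkene and leaves the trisubstituted ring alkene and the PMB ether. The sequence comes back to the route at 26.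

**Further compounds**

F1 | step 8 | (1S,2R)-2-(dimethylphenylsilyloxy)-2-[(S)-5-(tert-butyldimethylsilyloxy)-2-methylcyclopent-1-en-1-yl]-1-[(E)-2-(4-methoxybenzyloxy)ethenyl]cyclopropyl acetate | C[Si](C)(c1ccccc1)O[C@@]2(C3=C(C)CC[C@@H]3O[Si](C)(C)C(C)(C)C)C[C@]2(OC(C)=O)/C=C/OCc1ccc(OC)cc1
F2 | step 8 | (1S,4S,10R)-4-(tert-butyldimethylsilyloxy)-6-(dimethylphenylsilyloxy)-10-(4-methoxybenzyloxy)-1-methylbicyclo[5.3.0]deca-5,8-dien-8-yl acetate (daucane locants) | C[Si](C)(c1ccccc1)OC=2CC(OC(C)=O)=C[C@@H](OCc1ccc(OC)cc1)[C@@]3(C)CC[C@H](O[Si](C)(C)C(C)(C)C)C3=2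
F3 | step 11 | (1S,4S,5S,6R,10R)-4-(tert-butyldimethylsilyloxy)-10-(4-methoxybenzyloxy)-1,8-dimethylbicyclo[5.3.0]dec-8-en-6-ol (daucane locants; 6β-OH, C6 epimer of 20) | O[C@@H]2CC(C)=C[C@@H](OCc1ccc(OC)cc1)[C@@]3(C)CC[C@H](O[Si](C)(C)C(C)(C)C)[C@H]23
F4 | step 15 | (1S,4S,5S,6S,10R)-4-hydroxy-10-(4-methoxybenzyloxy)-1,8-dimethyl-4-(prop-1-en-2-yl)bicyclo[5.3.0]dec-8-en-6-yl 4-methoxybenzoate (daucane locants; 4β-OH) | COc1ccc(C(=O)O[C@H]2CC(C)=C[C@@H](OCc4ccc(OC)cc4)[C@@]3(C)CC[C@@](O)(C(C)=C)[C@H]23)cc1
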